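The pyrrolidine (N4, C3, C2, C1, C9a) is disconnected at C1–C2 and N4–C9a. Its carbons C9a and C3 each carry the γ-carbon of an α-methyl-γ-lactone (rings A and B), so each can serve as an N-acyliminium carbon, while C1 and C2 are plain CH2 groups. The key step is a one-pot [3+2] annulation: Negishi coupling of the L-serine-derived alkylzinc (C2, C3, N4) with (Z)-2-bromovinyl ethyl ether (C1, C9a) makes C1–C2, and acid then closes N4–C9a to a 5-ethoxyprolinate. Two vinylogous Mannich reactions, relayed by the serine carboxyl, attach rings A and B; an enamine/pyruvic acid annulation closes ring C and the azepine.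

Key step: step 3

Atom labels: pyrrolo[1,2-a]azepine numbering (N4; pyrrolidine C1, C2, C3, C9a; azepine C5 to C9). Ring A is the spiro lactone at C9 (C10, C11, C12), ring B the lactone on C3 (C16, C17, C18), ring C the butenolide fused at C5–C6.

Assumption: the C5 N,O-acetal configuration of the target is the thermodynamically preferred one, so the reversible closure of ring C delivers it.

Step 1
Reactants: 1 3-methylfuran-2(5H)-one
Product: 2 triisopropyl[(3-methylfuran-2-yl)oxy]silane
Conditions: TIPSOTf, Et3N, CH2Cl2, 0 °C to rt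
Reagents that add atoms: triisopropylsilyl trifluoromethanesulfonate, CC(C)[Si](C(C)C)(C(C)C)OS(=O)(=O)C(F)(F)F
Why: Soft enolisation of the butenolide by Et3N with O-silylation (silyl dienol ether formation) gives the aromatic 2-silyloxyfuran; no stereocentre is involved.

Step 2
Reactants: 2 triisopropyl[(3-methylfuran-2-yl)oxy]silane; 3 5-bromopent-1-ene
Product: 5 triisopropyl{[3-methyl-5-(pent-4-en-1-yl)furan-2-yl]oxy}silane, via furyllithium 4 (not isolated)
Conditions: s-BuLi, TMEDA, THF, −78 to 0 °C; then 3, 0 °C to rt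
Reagents that add atoms: none
Why: The C5–H next to the ring oxygen is the only acidic furan position, so lithiation and SN2 alkylation of the primary bromide (furyllithium alkylation) install the future C8–C5 chain as a pentenyl group whose terminal alkene masks the C5 aldehyde.

Step 3
Reactants: 6 methyl (2R)-2-[(tert-butoxycarbonyl)amino]-3-iodopropanoate; 7 (Z)-1-bromo-2-ethoxyethene
Product: 10 1-tert-butyl 2-methyl (2S)-5-ethoxypyrrolidine-1,2-dicarboxylate (both C5 epimers), via alkylzinc iodide 8 (not isolated), via enol ether 9 (not isolated)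
Conditions: Zn dust (TMSCl-activated), DMF, rt; Pd2(dba)3 (2.5 mol %), SPhos (10 mol %), 7, rt to 40 °C; then EtOH, camphorsulfonic acid, 40 °C, same flask
Reagents that add atoms: none
Why: Zinc inserts into the C–I bond to give the β-amido alkylzinc iodide 8; transmetalation to the vinylpalladium bromide formed from 7 and zerovalent palladium, then reductive elimination, forges C1–C2 (Negishi sp3–sp2 coupling, established for serine-derived organozinc reagents and vinyl halides) and gives enol ether 9, a masked γ-carbamoyl aldehyde. On acidification 9 is protonated at C1 and the carbamate nitrogen captures the oxocarbenium carbon C9a (5-exo-trig onto C=O+, the standard closure of N-acyl 4-aminobutanal equivalents to 2-alkoxypyrrolidines), which forms N4–C9a and the pyrrolidine ring. The only new stereocentre, the N,O-acetal carbon C9a, is allowed to form as an epimer mixture because both epimers ionise to the same N-acyliminium ion in step 4 (stereoconvergent), while C3 from L-serine is not touched. The selectivity needed is coupling in preference to β-elimination or protonation of 8; chelation of zinc by the carbamate and ester carbonyls in DMF and the electron-rich ligand SPhos should secure it.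

Step 4
Reactants: 10 1-tert-butyl 2-methyl (2S)-5-ethoxypyrrolidine-1,2-dicarboxylate; 5 triisopropyl{[3-methyl-5-(pent-4-en-1-yl)furan-2-yl]oxy}silane
Product: 11 1-tert-butyl 2-methyl (2S,5S)-5-[(2S)-4-methyl-5-oxo-2-(pent-4-en-1-yl)-2,5-dihydrofuran-2-yl]pyrrolidine-1,2-dicarboxylate
Conditions: TIPSOTf (10 mol %), CH2Cl2, −78 to 0 °C
Reagents that add atoms: none
Why: TIPSOTf ionises either epimer of 10 to one N-acyliminium ion and 5 attacks through its substituted C5 in a vinylogous Mukaiyama–Mannich reaction, anti to the C3 ester (2,5-trans, sets C9a) and through the usual open threo transition state (sets the quaternary C9), a pairing established for 5-alkyl-3-methyl-2-silyloxyfurans and 5-alkoxyprolinates.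

Step 5
Reactants: 11 1-tert-butyl 2-methyl (2S,5S)-5-[(2S)-4-methyl-5-oxo-2-(pent-4-en-1-yl)-2,5-dihydrofuran-2-yl]pyrrolidine-1,2-dicarboxylate
Product: 12 (2S,5S)-1-(tert-butoxycarbonyl)-5-[(2S)-4-methyl-5-oxo-2-(pent-4-en-1-yl)-2,5-dihydrofuran-2-yl]pyrrolidine-2-carboxylic acid
Conditions: LiOH·H2O, THF/H2O (3:1), 0 °C; then 1 M HCl to pH 3
Reagents that add atoms: lithium hydroxide, [Li+].[OH-]
Why: Hydroxide cleaves the methyl ester by acyl substitution (saponification), the butenolide without γ-hydrogen recloses on acidification if opened, and epimerisation at C3 would be harmless because C3 is planarised in step 6.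

Step 6
Reactants: 12 (2S,5S)-1-(tert-butoxycarbonyl)-5-[(2S)-4-methyl-5-oxo-2-(pent-4-en-1-yl)-2,5-dihydrofuran-2-yl]pyrrolidine-2-carboxylic acid
Product: 13 tert-butyl (2S)-5-methoxy-2-[(2S)-4-methyl-5-oxo-2-(pent-4-en-1-yl)-2,5-dihydrofuran-2-yl]pyrrolidine-1-carboxylate (both C5 epimers)
Conditions: graphite anode, stainless-steel cathode, undivided cell, constant current, MeOH, Et3N (0.2 equiv), 10 °C
Reagents that add atoms: methanol, CO
Why: Non-Kolbe (Hofer–Moest) anodic decarboxylation of the N-acyl α-amino acid: carboxylate oxidation, loss of CO2 and further oxidation give the C3 N-acyliminium ion, which methanol traps, at a potential below that needed to oxidise the terminal alkene or the butenolide.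

Step 7
Reactants: 13 tert-butyl (2S)-5-methoxy-2-[(2S)-4-methyl-5-oxo-2-(pent-4-en-1-yl)-2,5-dihydrofuran-2-yl]pyrrolidine-1-carboxylate; 2 triisopropyl[(3-methylfuran-2-yl)oxy]silane
Product: 14 tert-butyl (2S,5S)-2-[(2S)-4-methyl-5-oxo-2-(pent-4-en-1-yl)-2,5-dihydrofuran-2-yl]-5-[(2S)-4-methyl-5-oxo-2,5-dihydrofuran-2-yl]pyrrolidine-1-carboxylate
Conditions: TIPSOTf (10 mol %), CH2Cl2, −78 °C
Reagents that add atoms: none
Why: Second vinylogous Mukaiyama–Mannich reaction: C5 of 2 attacks the C3 N-acyliminium ion anti to the bulky C9a substituent (2,5-trans) through the threo transition state, which re-creates C3 on the face the carboxyl had occupied and sets C16.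

Step 8
Reactants: 14 tert-butyl (2S,5S)-2-[(2S)-4-methyl-5-oxo-2-(pent-4-en-1-yl)-2,5-dihydrofuran-2-yl]-5-[(2S)-4-methyl-5-oxo-2,5-dihydrofuran-2-yl]pyrrolidine-1-carboxylate
Product: 15 tert-butyl (2S,5S)-2-[(2S)-4-methyl-5-oxo-2-(4-oxobutyl)-2,5-dihydrofuran-2-yl]-5-[(2S)-4-methyl-5-oxo-2,5-dihydrofuran-2-yl]pyrrolidine-1-carboxylate
Conditions: OsO4 (2 mol %), NaIO4, 2,6-lutidine, 1,4-dioxane/H2O (3:1), rt
Reagents that add atoms: osmium tetroxide (catalytic oxygen carrier), O=[Os](=O)(=O)=O; sodium periodate, [Na+].[O-]I(=O)(=O)=O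
Why: Lemieux–Johnson oxidation: the electron-rich terminal alkene is dihydroxylated and cleaved by periodate far faster than the electron-poor trisubstituted butenolides, which unveils the C5 aldehyde.

Step 9
Reactants: 15 tert-butyl (2S,5S)-2-[(2S)-4-methyl-5-oxo-2-(4-oxobutyl)-2,5-dihydrofuran-2-yl]-5-[(2S)-4-methyl-5-oxo-2,5-dihydrofuran-2-yl]pyrrolidine-1-carboxylate; 16 pyruvic acid
Product: 19 tetracyclic N,O-acetal with rings A and B still unsaturated (10,11:17,18-tetradehydro-20; 3S,5S,9S,9aS,16S), via amino aldehyde 17 (not isolated), via cyclic enamine 18 (not isolated)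
Conditions: TFA/CH2Cl2 (1:4), 0 °C; evaporate; then 16 (3 equiv), 4 Å MS, 1,4-dioxane, 60 °C; aq. NaHCO3 work-up
Reagents that add atoms: none
Why: Proposed new method: after loss of the Boc group the secondary amine condenses with the C5 aldehyde to the seven-membered iminium ion/enamine 18 (7-exo-trig), whose nucleophilic C6 should add to the keto group of pyruvic acid; the enamine then expels the tertiary hydroxyl vinylogously to give a conjugated iminium ion whose cis carboxylate closes ring C on C5 (5-exo-trig), C5 settling under thermodynamic control by reversible ionisation of the N,O-acetal; the closest known reaction is the secondary-amine-mediated condensation of enolisable aldehydes with glyoxylic acid to 5-amino- and 5-hydroxy-2(5H)-furanones, here extended to an α-keto acid and made intramolecular in the amine, with the competing Mannich addition of the pyruvate enol expected to be reversible.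

Step 10
Reactants: 19 tetracyclic N,O-acetal with rings A and B still unsaturated
Product: 20 target CNP0155196.1 (3S,5S,9S,9aS,11R,16S,18S)
Conditions: H2 (1 atm), 5% Rh/C, EtOAc, rt
Reagents that add atoms: none
Why: Catalytic hydrogenation of the two trisubstituted butenolides (the tetrasubstituted, amino-deactivated ring C reacts far more slowly): ring B takes hydrogen anti to its C16 substituent, which sets C18 cis to it, and ring A should take hydrogen from the face syn to C9a, flanked only by H9a in the spiro-fused azepine as in related spiro-butenolides of this ring system, which sets C11.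

Compound list
1 | 3-methylfuran-2(5H)-one | CC1=CCOC1=O | starting material
2 | triisopropyl[(3-methylfuran-2-yl)oxy]silane | CC1=C(O[Si](C(C)C)(C(C)C)C(C)C)OC=C1 | intermediate
3 | 5-bromopent-1-ene | C=CCCCBr | starting material
4 | [4-methyl-5-(triisopropylsilyloxy)furan-2-yl]lithium | [Li]C1=CC(C)=C(O[Si](C(C)C)(C(C)C)C(C)C)O1 | intermediate
5 | triisopropyl{[3-methyl-5-(pent-4-en-1-yl)furan-2-yl]oxy}silane | C=CCCCC1=CC(C)=C(O[Si](C(C)C)(C(C)C)C(C)C)O1 | intermediate
6 | methyl (2R)-2-[(tert-butoxycarbonyl)amino]-3-iodopropanoate (Boc-3-iodo-L-alanine methyl ester) | CC(C)(C)OC(=O)N[C@@H](CI)C(=O)OC | starting material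
7 | (Z)-1-bromo-2-ethoxyethene | CCO/C=C\Br | starting material
8 | [(2R)-2-[(tert-butoxycarbonyl)amino]-3-methoxy-3-oxopropyl](iodo)zinc | CC(C)(C)OC(=O)N[C@@H](C[Zn]I)C(=O)OC | intermediate
9 | methyl (2S,4Z)-2-[(tert-butoxycarbonyl)amino]-5-ethoxypent-4-enoate | CCO/C=C\C[C@H](NC(=O)OC(C)(C)C)C(=O)OC | intermediate
10 | 1-tert-butyl 2-methyl (2S)-5-ethoxypyrrolidine-1,2-dicarboxylate (both C5 epimers) | CCOC1CC[C@@H](C(=O)OC)N1C(=O)OC(C)(C)C | intermediate
11 | 1-tert-butyl 2-methyl (2S,5S)-5-[(2S)-4-methyl-5-oxo-2-(pent-4-en-1-yl)-2,5-dihydrofuran-2-yl]pyrrolidine-1,2-dicarboxylate | C=CCCC[C@]1(C=C(C)C(=O)O1)[C@@H]1CC[C@@H](C(=O)OC)N1C(=O)OC(C)(C)C | intermediate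
12 | (2S,5S)-1-(tert-butoxycarbonyl)-5-[(2S)-4-methyl-5-oxo-2-(pent-4-en-1-yl)-2,5-dihydrofuran-2-yl]pyrrolidine-2-carboxylic acid | C=CCCC[C@]1(C=C(C)C(=O)O1)[C@@H]1CC[C@@H](C(=O)O)N1C(=O)OC(C)(C)C | intermediate
13 | tert-butyl (2S)-5-methoxy-2-[(2S)-4-methyl-5-oxo-2-(pent-4-en-1-yl)-2,5-dihydrofuran-2-yl]pyrrolidine-1-carboxylate (both C5 epimers) | C=CCCC[C@]1(C=C(C)C(=O)O1)[C@@H]1CCC(OC)N1C(=O)OC(C)(C)C | intermediate
14 | tert-butyl (2S,5S)-2-[(2S)-4-methyl-5-oxo-2-(pent-4-en-1-yl)-2,5-dihydrofuran-2-yl]-5-[(2S)-4-methyl-5-oxo-2,5-dihydrofuran-2-yl]pyrrolidine-1-carboxylate | C=CCCC[C@]1(C=C(C)C(=O)O1)[C@@H]1CC[C@@H]([C@@H]2C=C(C)C(=O)O2)N1C(=O)OC(C)(C)C | intermediate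
15 | tert-butyl (2S,5S)-2-[(2S)-4-methyl-5-oxo-2-(4-oxobutyl)-2,5-dihydrofuran-2-yl]-5-[(2S)-4-methyl-5-oxo-2,5-dihydrofuran-2-yl]pyrrolidine-1-carboxylate | O=CCCC[C@]1(C=C(C)C(=O)O1)[C@@H]1CC[C@@H]([C@@H]2C=C(C)C(=O)O2)N1C(=O)OC(C)(C)C | intermediate
16 | pyruvic acid (2-oxopropanoic acid) | CC(=O)C(=O)O | starting material
17 | 4-[(2S)-4-methyl-2-[(2S,5S)-5-[(2S)-4-methyl-5-oxo-2,5-dihydrofuran-2-yl]pyrrolidin-2-yl]-5-oxo-2,5-dihydrofuran-2-yl]butanal (trifluoroacetate salt in the flask) | O=CCCC[C@]1(C=C(C)C(=O)O1)[C@@H]1CC[C@@H]([C@@H]2C=C(C)C(=O)O2)N1 | intermediate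
18 | cyclic enamine: 2,3,7,8,9,9a-hexahydro-1H-pyrrolo[1,2-a]azepine with C5=C6, butenolide ring A spiro at C9 and butenolide ring B on C3 (3S,9S,9aS,16S) | C1=CCC[C@]2(C=C(C)C(=O)O2)[C@@H]2CC[C@@H]([C@@H]3C=C(C)C(=O)O3)N12 | intermediate
19 | tetracyclic N,O-acetal with rings A and B still unsaturated: 10,11:17,18-tetradehydro-20 (3S,5S,9S,9aS,16S) | CC1=C2CC[C@]3(C=C(C)C(=O)O3)[C@@H]3CC[C@@H]([C@@H]4C=C(C)C(=O)O4)N3[C@H]2OC1=O | intermediate
20 | target CNP0155196.1 (3S,5S,9S,9aS,11R,16S,18S) | CC1=C2CC[C@]3(C[C@@H](C)C(=O)O3)[C@@H]3CC[C@@H]([C@@H]4C[C@H](C)C(=O)O4)N3[C@H]2OC1=O | target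

Total step count: 10.
Longest linear sequence: 9 steps (steps 1, 2, 4, 5, 6, 7, 8, 9, 10 from 1; the branch from 6 is 8 steps).

Steps most likely to fail

Step 9 (proposed new method). Mannich addition of the pyruvic acid enol to the iminium ion, or self-condensation of the enamine/iminium pair, may outrun addition of C6 to the keto group, so that ring C does not form. The fallback uses known chemistry, sets out from 15 and returns at 19. After removal of the Boc group with TFA and neutralisation, the cyclic enamine 18 is C-acylated at C6 with ethyl chlorooxoacetate and Et3N (Stork enamine acylation) to give the vinylogous amide keto ester F1. Chemoselective methyl transfer to the keto group with MeTi(OiPr)3 gives the tertiary carbinol F2. Warming F2 with TFA in wet CH2Cl2 ionises the hydroxyl through the enamine, and lactonisation onto C5 with loss of ethanol gives 19.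

Step 10. Hydrogenolysis of the allylic C5–O bond, slow saturation of ring C, or delivery of hydrogen to the C8 face of ring A may erode the final reduction. The fallback sets out from 19 and returns at 20. Conjugate reduction with Stryker's reagent [(Ph3P)CuH]6 in toluene delivers hydride only to the β-carbons C10 and C17 of the two trisubstituted butenolides, without hydrogenolysis and without touching ring C. Protonation on work-up should give 20, accompanied if ring A is protonated from the wrong face by the C11 epimer F3. Catalytic DBU should equilibrate F3 to 20, in which the C11 methyl is trans to the bulkier C9a substituent and the C18 methyl keeps its preferred cis arrangement.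

Step 6. Anodic over-oxidation (terminal alkene, methoxylation next to the butenolide) or electrode passivation may erode the decarboxylative methoxylation. The fallback sets out from 12 and returns at 14. Acid 12 is converted with 2-mercaptopyridine N-oxide and DCC into the O-acyl thiohydroxamate (Barton ester) F4, which is irradiated with visible light without isolation; radical decarboxylation and group transfer give the C3 pyridin-2-yl thioaminal F5. AgOTf in CH2Cl2 at −40 °C ionises F5 to the same N-acyliminium ion, and addition of furan 2 gives 14.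

Further compounds
F1 | step 9 | ethyl 2-oxo-2-(enamin-6-yl)acetate: cyclic enamine 18 carrying C(=O)CO2Et on C6 (3S,9S,9aS,16S) | C1=C(C(=O)C(=O)OCC)CC[C@]2(C=C(C)C(=O)O2)[C@@H]2CC[C@@H]([C@@H]3C=C(C)C(=O)O3)N12
F2 | step 9 | ethyl 2-hydroxy-2-(enamin-6-yl)propanoate: cyclic enamine 18 carrying C(OH)(CH3)CO2Et on C6 (both carbinol epimers) | C1=C(C(C)(O)C(=O)OCC)CC[C@]2(C=C(C)C(=O)O2)[C@@H]2CC[C@@H]([C@@H]3C=C(C)C(=O)O3)N12
F3 | step 10 | C11 epimer of 20 (3S,5S,9S,9aS,11S,16S,18S) | CC1=C2CC[C@]3(C[C@H](C)C(=O)O3)[C@@H]3CC[C@@H]([C@@H]4C[C@H](C)C(=O)O4)N3[C@H]2OC1=O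
F4 | step 6 | 2-thioxopyridin-1(2H)-yl ester (Barton ester) of acid 12 | C=CCCC[C@]1(C=C(C)C(=O)O1)[C@@H]1CC[C@@H](C(=O)ON2C=CC=CC2=S)N1C(=O)OC(C)(C)C
F5 | step 6 | tert-butyl (2S)-2-[(2S)-4-methyl-5-oxo-2-(pent-4-en-1-yl)-2,5-dihydrofuran-2-yl]-5-(pyridin-2-ylsulfanyl)pyrrolidine-1-carboxylate (both C5 epimers) | C=CCCC[C@]1(C=C(C)C(=O)O1)[C@@H]1CCC(Sc2ccccn2)N1C(=O)OC(C)(C)C
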